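(The runs were computed on assumed constants, and the scatter is random.)

Put two questions to these flasks: is the target still moving at the asked time, and what does a plateau pay per equivalent of reagent at each temperature?

| flask | starting material | reagent | second substrate | protic impurity | temperature | remark | time |
|---|---|---|---|---|---|---|---|
| east | 0.050 M | 0.35 equiv | 1 equiv | 2.5 mM | 25 °C | run made earlier |  |
| west | 0.050 M | 1.4 equiv | 1 equiv | 2.5 mM | 45 °C | run made earlier |  |
| north-west | 0.050 M | 0.70 equiv | 1 equiv | 5 mM | 25 °C | run made earlier |  |
| midnight | 0.050 M | 0.700 equiv | 1.00 equiv | 2.50 mM | 30 °C |  | 3.0 min |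
| summer | 0.050 M | 0.700 equiv | 1.00 equiv | 2.50 mM | 45 °C |  | 3.0 min |
| dusk | 0.050 M | 0.700 equiv | 1.00 equiv | 2.50 mM | 60 °C |  | 3.0 min |

east run (percent of the starting material charged): time / min: target / % = 0.833: 10; 2.00: 7; 2.50: 6; 4.00: 9

west run (percent of the starting material charged): time / s: target / % = 10.0: 23; 20.0: 19; 40.0: 20; 120: 22

north-west run (percent of the starting material charged): time / min: target / % = 0.417: 19; 1.33: 17; 2.50: 20; 4.00: 18

(standard deviation of a reading: 1.5 percentage points)

* the flask with the highest amount of target, in percent of the starting material charged ("all alike" if they lie within 1.5 percentage points) (midnight / summer / dusk / all alike)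
* final target, as a percentage of the starting material charged, in midnight
* final target, as a percentage of the starting material charged, in summer
* final target, as a percentage of the starting material charged, in dusk

Answer the first from the readings themselves. East reads 10% at 0.833 min and 9% at 4.00 min, and west reads 23% at 10.0 s and 22% at 120 s, each pair closer than the scatter of 1.5 percentage points, so treat the target as standing on a plateau well before 3.0 min, and ask the plateau for its number.

Take the mean plateau target, as a fraction of the starting material charged, and divide it by the equivalents of reagent: west gives 15.0%, and call this fraction the plateau share. At 25 °C, east gives 22.9% and north-west 26.4%, although north-west has twice the reagent and twice the protic impurity, so assume that the share does not depend on loading, leave the impurity out of the sum, and pool these two runs into 25.2%.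

Under that assumption, going from 25 °C in east and north-west to 45 °C in west multiplies the share by 0.594; spread that factor evenly over the degrees, stepping past the hottest run for dusk, and multiply by 0.700 equiv. This gives 15.5% in midnight, 10.5% in summer and 7.11% in dusk, which puts midnight highest.

The forecast also names midnight, with 17% (14% to 20%), 12% (8.5% to 17%) and 8% (4% to 15%), each a little above this reckoning, on the ground that “a wasteful path with higher activation energy wins when hot”.

The flasks give 15.1% in midnight, 10.6% in summer and 6.76% in dusk, so the highest is midnight.

    starting material + reagent ⇌ target (K = 5.91 M⁻¹, k = 9.03 M⁻¹ s⁻¹, Ea = 43.0 kJ mol⁻¹, ΔH = −13.0 kJ mol⁻¹)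
    second substrate + reagent ⇌ second product (K = 32.7 M⁻¹, k = 73.4 M⁻¹ s⁻¹, Ea = 40.0 kJ mol⁻¹, ΔH = 35.0 kJ mol⁻¹)
    second substrate + protic impurity → quenched substrate (k = 8.82 M⁻¹ s⁻¹, Ea = 47.0 kJ mol⁻¹)
    starting material + target → side product (k = 0.0586 M⁻¹ s⁻¹, Ea = 52.0 kJ mol⁻¹)
    target → over-reaction product (k = 0.00219 s⁻¹, Ea = 85.0 kJ mol⁻¹)
    (constants at 60 °C)

Now use the west share on the neighbour of summer, charged with 0.280 equiv of reagent, its other charges and its time held as in summer. The share of 15.0% on that charge reckons 4.20% of target, and the neighbour of summer stands at 4.34%, with 45% of its reagent still unbound and 93% of its starting material still there.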